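The single-handed catalyst in the flask works on both mirror-image substrates at once, charged at [left-handed substrate] = [right-handed substrate] = 10 mM with [reagent] = 20.0 mM.

in all of them: catalyst 99 µM; added ligand 91 µM
- south-west: left-handed substrate 5 mM; right-handed substrate 5 mM; reagent 20 mM; run made earlier
- flask: left-handed substrate 10 mM; right-handed substrate 10 mM; reagent 20.0 mM; time 40 min

south-west run (percent of the left-handed substrate and right-handed substrate together charged)

| time / min | left-handed substrate / % | right-handed substrate / % |
|---|---|---|
| 1.50 | 44.1 | 48.5 |
| 3.00 | 39.2 | 44.2 |
| 5.00 | 34.4 | 40.9 |
| 6.00 | 30.2 | 40.6 |
| 8.00 | 27.8 | 40.1 |

(scatter of a reading: 1 percentage point)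

- catalyst is single-handed; left-handed substrate and right-handed substrate are mirror images of each other, charged as a racemate, each of them at the stated concentration
- the numbers in the tables scatter by 1 percentage point (one standard deviation)
- steps thought possible: left-handed substrate <-> right-handed substrate; catalyst + added ligand <-> idle complex; reagent + catalyst + right-handed substrate -> catalyst + right-handed product; reagent <-> dormant form; reagent + catalyst + left-handed substrate -> catalyst + left-handed product
- an excess is the difference of the two amounts in percent of their sum
- an excess is below zero if the other one leads

1. part of the left-handed substrate and right-handed substrate charged together that has reacted at 40 min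
2. excess of left-handed product over right-handed product in the product at 40 min
3. excess of right-handed substrate over left-handed substrate among what is left of the two at 40 min

The last south-west reading, at 8.00 min, gives 2.66 for the apparent selectivity factor, the logarithm of the fraction of left-handed substrate left over the logarithm of the fraction of right-handed substrate left. While each substrate reacts in proportion to its own amount and neither turns into the other, the shared reagent and catalyst cancel from this ratio.

In the flask, the reagent charge equals the two substrates together. My own reckoning assumes that each substrate reacting uses one reagent and that the mean [reagent] is 0.5 of the charge, so 40 min count as 20.0 min at the south-west pace. That leaves 23.1% of the left-handed substrate and, by the ratio, 57.6% of the right-handed substrate. So c is 59.7%, eP is 28.9% and eS is 42.8%.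

The forecast gives other numbers: c 67% (56% to 75%), higher, eP 24% (17% to 35%) and eS 47% (30% to 62%). Of interconversion it says “there is no clear sign of it”.

The flask gives c 63.0%, eP 39.2%, above the forecast's range, and eS 24.5%, below it.

    left-handed substrate ⇌ right-handed substrate (k = 3.06 × 10⁻⁴ s⁻¹)
    catalyst + added ligand ⇌ idle complex, settled at all times (K = 5500 M⁻¹)
    reagent + catalyst + right-handed substrate → catalyst + right-handed product (k = 332 M⁻² s⁻¹)
    reagent ⇌ dormant form (K = 0.320, k = 3.86 × 10⁻⁴ s⁻¹)
    reagent + catalyst + left-handed substrate → catalyst + left-handed product (k = 1050 M⁻² s⁻¹)

In the flask, 28% of the left-handed substrate and 46% of the right-handed substrate remain of their charges at 40.0 min. The same ratio is therefore 1.64, lower than the south-west reading. The interconversion step by itself, both ways together, relaxes with a half-life of 18.9 min, shorter than the run, and in the flask its backward turnover is 147% of the forward one. The neighbouring flask, with [reagent] = 5.0 mM, reaches c 19.7%. It keeps 76% of the left-handed substrate charge and 84% of the right-handed substrate charge, a ratio of 1.56.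

(The readings come from a simulation for an exercise, noise included.)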